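**Retrosynthetic overview**
- Feature (flavanone numbering): ring-A carbons C5–C8 plus the CH2CH2OH arm on C6 form the skeleton of an α-acyl-γ-butyrolactone. C5 is the lactone C=O, the arm OH is the lactone ring O, C7 is the acyl C=O and C8 is the acyl α-CH2. O1–C2–C3–C4–C4a–C8a are a 2-aryl-2,3-dihydropyran-4-one.
- Laxiflorin ⇒ its 4'-O-TBS ether ⇒ cut C8–C8a and C4a–C5 (ring A). This gives an (S)-5-bromo-dihydropyranone as a C4a≡C8a equivalent, plus the bis-silyl dienol ether of the prenylated acyl-lactone.
- Bromo-pyranone ⇒ α-bromination of the pyranone made from TBS-vanillin and Danishefsky's diene by catalytic asymmetric hetero-Diels–Alder reaction, which sets C2.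
- Diene ⇒ γ-prenylation of the α-acetyl-γ-butyrolactone dianion, then O-silylation in two stages.
- Ring order: B (vanillin) → C (hetero-Diels–Alder) → A ([4+2] benzannulation). O1–C8a exists before ring A, so no C6/C8 or O1/O5 choice arises.

Key step: step 7

Assumption: the (S)-H8-BINOL–titanium catalyst is taken to leave the Si face of the aryl aldehyde open, because the (R)-series delivers carbon nucleophiles to the Re face of benzaldehyde. The sense is confirmed on the dihydropyranone, and the antipodal ligand is used if it proves opposite.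
Flavanone locants (O1, C2 … C8a) are used throughout, also for the fragments.

**Step 1**
Reactants: 1 vanillin
Product: 2 4-(tert-butyldimethylsilyloxy)-3-methoxybenzaldehyde
Conditions: TBSCl (1.1 equiv), imidazole (1.1 equiv), CH2Cl2, 0 → 23 °C
Reagents that add atoms: tert-butyldimethylsilyl chloride, CC(C)(C)[Si](C)(C)Cl
Why: Imidazole-promoted O-silylation of a phenol; the aryl TBS ether should tolerate the Lewis-acid, NBS and weakly acidic steps ahead and can be removed at the end without base.

**Step 2**
Reactants: 2 4-(tert-butyldimethylsilyloxy)-3-methoxybenzaldehyde; 3 (E)-1-methoxy-3-(trimethylsilyloxy)buta-1,3-diene (Danishefsky's diene)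
Product: 5 (S)-2-[4-(tert-butyldimethylsilyloxy)-3-methoxyphenyl]-2,3-dihydro-4H-pyran-4-one, via silylated aldol adduct 4 (not isolated)
Conditions: (S)-H8-BINOL (11 mol %), Ti(OiPr)4 (10 mol %), 4 Å MS, toluene, 0 °C; then TFA (0.2 equiv), CH2Cl2, 0 °C
Reagents that add atoms: none
Why: Catalytic asymmetric hetero-Diels–Alder reaction in its Mukaiyama-aldol/cyclisation variant: the chiral titanium biaryldiolate binds the aldehyde and lets the diene terminus reach only the Si face, which sets C2 as S in 4, and acid then closes ring C by oxa-Michael addition and loss of methanol without touching the new C–O bond.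

**Step 3**
Reactants: 5 (S)-2-aryl-2,3-dihydro-4H-pyran-4-one
Product: 6 (S)-5-bromo-2-[4-(tert-butyldimethylsilyloxy)-3-methoxyphenyl]-2,3-dihydro-4H-pyran-4-one
Conditions: NBS (1.0 equiv), CH2Cl2, −20 → 0 °C, dark
Reagents that add atoms: N-bromosuccinimide, O=C1CCC(=O)N1Br
Why: Electrophilic α-halogenation of a vinylogous ester (bromonium transfer to pyranone C5, the enol-ether β-carbon, then loss of H-5); low temperature, a non-polar solvent and one equivalent of NBS should keep ring B and the C2 centre untouched.

**Step 4**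
Reactants: 7 α-acetyl-γ-butyrolactone; 8 prenyl bromide
Product: 10 3-(5-methylhex-4-enoyl)dihydrofuran-2(3H)-one, via dilithium dianion 9 (not isolated)
Conditions: LDA (2.2 equiv), THF, −78 → 0 °C; 8 (1.0 equiv), −78 → 0 °C; 1 M HCl
Reagents that add atoms: none
Why: γ-Alkylation of a β-dicarbonyl dianion: the more basic carbanion on the acetyl methyl group displaces the allylic bromide (SN2) while the stabilised α-enolate stays inert, and the α-centre of 10 is labile and of no consequence.

**Step 5**
Reactants: 10 3-(5-methylhex-4-enoyl)dihydrofuran-2(3H)-one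
Product: 11 3-[5-methyl-1-(trimethylsilyloxy)hex-4-enylidene]dihydrofuran-2(3H)-one (E/Z mixture)
Conditions: TMSCl (1.8 equiv), Et3N (1.6 equiv), toluene, 23 °C; filtration under argon
Reagents that add atoms: trimethylsilyl chloride, C[Si](C)(C)Cl
Why: O-Silylation of the enol of a β-keto lactone under amine base, the first stage of the usual preparation of 1,3-bis(silyloxy)dienes; the C6=C7 geometry is irrelevant because that bond becomes the central single bond of the diene.

**Step 6**
Reactants: 11 mono-silyl enol ether
Product: 13 (Z)-3-[5-methyl-1-(trimethylsilyloxy)hexa-1,4-dienyl]-2-(trimethylsilyloxy)-4,5-dihydrofuran, via lithium dienolate 12 (not isolated)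
Conditions: LDA (1.3 equiv), THF, −78 °C; TMSCl (1.5 equiv), −78 → 23 °C; pentane, filtration under argon
Reagents that add atoms: trimethylsilyl chloride, C[Si](C)(C)Cl
Why: Kinetic γ-deprotonation of the silyloxy-enoate gives the extended lactone enolate 12, which TMSCl traps on oxygen (silyl ketene acetal formation); the chain on C8 should turn away from the dihydrofuran ring (Z), the geometry that can reach the s-cis conformation.

**Step 7**
Reactants: 6 (S)-5-bromo-dihydropyranone; 13 bis-silyl dienol ether
Product: 16 (2S)-2-[4-(tert-butyldimethylsilyloxy)-3-methoxyphenyl]-5,7-dihydroxy-6-(2-hydroxyethyl)-8-(3-methylbut-2-enyl)chroman-4-one, via tricyclic bromo ketal 14 (not isolated), via enolised bromo dione 15 (not isolated)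
Conditions: 13 (2.5 equiv), Eu(fod)3 (10 mol %), CH2Cl2, 12 kbar, 25 °C; then AgOAc (1.5 equiv), AcOH–THF–H2O, 0 → 25 °C, dark
Reagents that add atoms: none
Why: Proposed new method: the largest HOMO coefficient of the trioxygenated diene 13 lies on its only terminus without oxygen (C8) and the largest LUMO coefficient of 6 on the oxygen-bearing enone β-carbon (C8a), so C8–C8a should form first and the C5 ketene-acetal carbon then joins C4a, either as the late half of one asynchronous [4+2] event or as 6-(enolexo)-exo-trig attack of the bromo-enolate on the silyloxy(alkoxy)carbenium ion, which closes ring A as tricyclic ketal 14, with 12 kbar and a mild oxophilic europium chelate chosen to offset the vinylogous-ester deactivation of 6 without Brønsted acid or base. Since Br-4a and H-8a are cis in 14 and H-8a is not acidified by any carbonyl group, an E2 or E1cB loss of HBr at this stage is not counted on; instead aqueous acetic acid cleaves both O–Si bonds, the C5 hemiketal opens so that the former lactone oxygen becomes the side-chain hydroxyl, and the enolised 2-bromo-1,3-dione 15 ionises at C4a under silver assistance, as α-halo ketones do on the way to 2-oxyallyl cations, to a cation that is the C8a-protonated arene and should give 16 by loss of H-8a. The closest known reaction types are the benzannulations of 1,1-dioxygenated 3-silyloxydienes with halo-quinones, the cycloadditions of chromones that carry an acceptor at C3, and Michael–Dieckmann annulations of the Staunton–Weinreb kind, none of which has been shown on a 2,3-dihydropyran-4-one or with a lactone as the ketene-acetal half. Two selectivities are needed: orientation, secured by the polarity match above and by the fully substituted C6, which shuts the competing [3+3] mode through the central carbon, and retention of the silylated rather than the ring oxygen on C5, secured by hydrolytic Si–O cleavage instead of Lewis-acid ionisation of the ketal. No lasting stereocentre is created, because C4a, C5, C8 and C8a all become sp2, and C2 should keep its configuration since neither its C–O nor its C–H bond takes part and the medium stays neutral to weakly acidic.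

**Step 8**
Reactants: 16 4'-O-TBS-laxiflorin
Product: 17 laxiflorin, (2S)-5,7-dihydroxy-2-(4-hydroxy-3-methoxyphenyl)-6-(2-hydroxyethyl)-8-(3-methylbut-2-enyl)chroman-4-one
Conditions: TBAF–AcOH (1:1, 1.2 equiv), THF, 0 °C
Reagents that add atoms: none
Why: Fluoride-induced cleavage of an aryl silyl ether; acetic acid buffers fluoride and the phenoxides so that the retro-oxa-Michael opening of ring C, the racemisation path of flavanones, cannot start, and the prenyl group, primary alcohol and chelated ketone are inert.

**Compound list**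
1 | vanillin | COc1cc(C=O)ccc1O | starting material
2 | 4-(tert-butyldimethylsilyloxy)-3-methoxybenzaldehyde | COc1cc(C=O)ccc1O[Si](C)(C)C(C)(C)C | intermediate
3 | (E)-1-methoxy-3-(trimethylsilyloxy)buta-1,3-diene | CO/C=C/C(=C)O[Si](C)(C)C | starting material
4 | (S,E)-5-aryl-1-methoxy-5-(trimethylsilyloxy)pent-1-en-3-one (silylated aldol adduct, not isolated) | CO/C=C/C(=O)C[C@H](O[Si](C)(C)C)c1ccc(O[Si](C)(C)C(C)(C)C)c(OC)c1 | intermediate
5 | (S)-2-[4-(TBS-oxy)-3-methoxyphenyl]-2,3-dihydro-4H-pyran-4-one | COc1cc([C@@H]2CC(=O)C=CO2)ccc1O[Si](C)(C)C(C)(C)C | intermediate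
6 | (S)-5-bromo-2-[4-(TBS-oxy)-3-methoxyphenyl]-2,3-dihydro-4H-pyran-4-one | COc1cc([C@@H]2CC(=O)C(Br)=CO2)ccc1O[Si](C)(C)C(C)(C)C | intermediate
7 | α-acetyl-γ-butyrolactone | CC(=O)C1CCOC1=O | starting material
8 | prenyl bromide | CC(C)=CCBr | starting material
9 | dilithium dianion of 7 (not isolated) | [Li+].[Li+].C=C([O-])C1=C([O-])OCC1 | intermediate
10 | 3-(5-methylhex-4-enoyl)dihydrofuran-2(3H)-one (α-centre labile) | CC(C)=CCCC(=O)C1CCOC1=O | intermediate
11 | 3-[5-methyl-1-(trimethylsilyloxy)hex-4-enylidene]dihydrofuran-2(3H)-one (E/Z mixture) | CC(C)=CCCC(O[Si](C)(C)C)=C1CCOC1=O | intermediate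
12 | lithium dienolate of 11 (not isolated) | [Li+].CC(C)=CC/C=C(\O[Si](C)(C)C)C1=C([O-])OCC1 | intermediate
13 | (Z)-bis-TMS dienol ether of 10 | CC(C)=CC/C=C(\O[Si](C)(C)C)C1=C(O[Si](C)(C)C)OCC1 | intermediate
14 | tricyclic bromo ketal, the [4+2] adduct (2S; C4a, C5, C8, C8a transient and undefined; not isolated) | COc1cc([C@@H]2CC(=O)C3(Br)C(O2)C(CC=C(C)C)C(O[Si](C)(C)C)=C4CCOC43O[Si](C)(C)C)ccc1O[Si](C)(C)C(C)(C)C | intermediate
15 | enolised 4a-bromo-5,7-dione with free hydroxyethyl arm (2S; C4a, C8, C8a transient; not isolated) | COc1cc([C@@H]2CC(=O)C3(Br)C(O2)C(CC=C(C)C)C(O)=C(CCO)C3=O)ccc1O[Si](C)(C)C(C)(C)C | intermediate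
16 | (2S)-4'-O-TBS-laxiflorin | COc1cc([C@@H]2CC(=O)c3c(O)c(CCO)c(O)c(CC=C(C)C)c3O2)ccc1O[Si](C)(C)C(C)(C)C | intermediate
17 | laxiflorin | COc1cc([C@@H]2CC(=O)c3c(O)c(CCO)c(O)c(CC=C(C)C)c3O2)ccc1O | target

**Total steps:** 8. **Longest linear sequence:** 5 (steps 1, 2, 3, 7, 8 or steps 4, 5, 6, 7, 8).

**Steps most likely to fail**

**1. Step 7.**
- The first C–C bond may form too slowly on the push–pull enone.
- Silyl migration to the enolate oxygen may stop the sequence at the open Michael stage.
- During aromatisation, expulsion of O1 from C8a and transfer of positive bromine from C4a may outrun loss of bromide.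

Fallback (known reactions only; ring A comes from the aromatic pool, all harsh steps run on an achiral chromone, and C2 is set last). It sets out from prenyl bromide 8 and comes back at 17.
- Commercial 5,7-dihydroxychromen-4-one is protected at the non-chelated 7-OH (MOMCl, iPr2NEt) as 5-hydroxy-7-(methoxymethoxy)chromen-4-one F1.
- O-Allylation (allyl bromide, K2CO3, DMF) gives 5-allyloxy-7-(methoxymethoxy)chromen-4-one F2.
- Heating in PhNEt2 at 190 °C follows. The aromatic Claisen rearrangement can end only at C6 and should give 6-allyl-5-hydroxy-7-(methoxymethoxy)chromen-4-one F3.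
- Lemieux–Johnson cleavage (OsO4 cat., NaIO4, 2,6-lutidine) gives 2-[5-hydroxy-7-(methoxymethoxy)-4-oxochromen-6-yl]acetaldehyde F4.
- NaBH(OAc)3 reduces it to 5-hydroxy-6-(2-hydroxyethyl)-7-(methoxymethoxy)chromen-4-one F5.
- MOMCl/iPr2NEt gives 5-hydroxy-7-(methoxymethoxy)-6-[2-(methoxymethoxy)ethyl]chromen-4-one F6.
- O-Alkylation with 8 (K2CO3, DMF) gives the 5-prenyl ether F7.
- In F7 both ortho positions are blocked, so the Claisen–Cope cascade (Eu(fod)3, PhCl, heat) should carry the prenyl group to C8, giving 5-hydroxy-7-(methoxymethoxy)-6-[2-(methoxymethoxy)ethyl]-8-prenylchromen-4-one F8.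
- Rhodium(I)-catalysed asymmetric 1,4-addition of commercial [4-(tert-butyldimethylsilyloxy)-3-methoxyphenyl]boronic acid, with the chiral bisphosphine antipode that leads to 2S, gives the protected (2S)-flavanone F9.
- HCl in MeOH removes both MOM groups and the silyl ether to reach 17.

**2. Step 3.** Electrophilic bromination of the silyloxy-anisole ring B, or over-bromination, may compete with attack at pyranone C5.

Fallback: bromine is placed on the four-carbon partner before ring B is present. It sets out from 2 and comes back at 6.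
- Commercial (E)-4-methoxybut-3-en-2-one takes up Br2 (CH2Cl2, −78 °C) to give 3,4-dibromo-4-methoxybutan-2-one F10.
- Et3N eliminates HBr to give (Z)-3-bromo-4-methoxybut-3-en-2-one F11.
- TMSOTf/Et3N gives (Z)-2-bromo-1-methoxy-3-(trimethylsilyloxy)buta-1,3-diene F12.
- The titanium-catalysed hetero-Diels–Alder reaction of F12 with 2, followed by the acid treatment of step 2, should give 6 directly.

**3. Step 2.** The electron-rich aldehyde may show low turnover or poor facial selectivity. Enantiopurity may also erode by benzylic ionisation during the acid-induced ring closure.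

Fallback: the stereocentre is secured by separation instead of catalysis. It sets out from 2 and 3 and comes back at 5.
- BF3·OEt2 (Et2O, −78 °C, then TFA) gives the racemic dihydropyranone F13.
- Preparative chromatography on a polysaccharide chiral phase delivers 5 beside its (R)-enantiomer F14.

**Further compounds**
F1 | step 7 | 5-hydroxy-7-(methoxymethoxy)chromen-4-one | COCOc1cc(O)c2c(=O)ccoc2c1
F2 | step 7 | 5-allyloxy-7-(methoxymethoxy)chromen-4-one | C=CCOc1cc(OCOC)cc2occc(=O)c12
F3 | step 7 | 6-allyl-5-hydroxy-7-(methoxymethoxy)chromen-4-one | C=CCc1c(OCOC)cc2occc(=O)c2c1O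
F4 | step 7 | 2-[5-hydroxy-7-(methoxymethoxy)-4-oxochromen-6-yl]acetaldehyde | O=CCc1c(OCOC)cc2occc(=O)c2c1O
F5 | step 7 | 5-hydroxy-6-(2-hydroxyethyl)-7-(methoxymethoxy)chromen-4-one | OCCc1c(OCOC)cc2occc(=O)c2c1O
F6 | step 7 | 5-hydroxy-7-(methoxymethoxy)-6-[2-(methoxymethoxy)ethyl]chromen-4-one | COCOCCc1c(OCOC)cc2occc(=O)c2c1O
F7 | step 7 | 7-(methoxymethoxy)-6-[2-(methoxymethoxy)ethyl]-5-(3-methylbut-2-enyloxy)chromen-4-one | COCOCCc1c(OCOC)cc2occc(=O)c2c1OCC=C(C)C
F8 | step 7 | 5-hydroxy-7-(methoxymethoxy)-6-[2-(methoxymethoxy)ethyl]-8-(3-methylbut-2-enyl)chromen-4-one | COCOCCc1c(OCOC)c(CC=C(C)C)c2occc(=O)c2c1O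
F9 | step 7 | (2S)-2-[4-(TBS-oxy)-3-methoxyphenyl]-5-hydroxy-7-(methoxymethoxy)-6-[2-(methoxymethoxy)ethyl]-8-(3-methylbut-2-enyl)chroman-4-one | COc1cc([C@@H]2CC(=O)c3c(O)c(CCOCOC)c(OCOC)c(CC=C(C)C)c3O2)ccc1O[Si](C)(C)C(C)(C)C
F10 | step 3 | 3,4-dibromo-4-methoxybutan-2-one | COC(Br)C(Br)C(C)=O
F11 | step 3 | (Z)-3-bromo-4-methoxybut-3-en-2-one | CO/C=C(\Br)C(C)=O
F12 | step 3 | (Z)-2-bromo-1-methoxy-3-(trimethylsilyloxy)buta-1,3-diene | CO/C=C(\Br)C(=C)O[Si](C)(C)C
F13 | step 2 | racemic 2-[4-(TBS-oxy)-3-methoxyphenyl]-2,3-dihydro-4H-pyran-4-one | COc1cc(C2CC(=O)C=CO2)ccc1O[Si](C)(C)C(C)(C)C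
F14 | step 2 | (R)-2-[4-(TBS-oxy)-3-methoxyphenyl]-2,3-dihydro-4H-pyran-4-one | COc1cc([C@H]2CC(=O)C=CO2)ccc1O[Si](C)(C)C(C)(C)C
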